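## Structural features

1. The target is a (2S)-flavanone. A phloroglucinol-type A ring (C4a, C5, C6, C7, C8, C8a) is fused through C4a–C8a to a 2,3-dihydropyran-4-one C ring (O1, C2, C3, C4). C2 carries a 3,4-dimethoxyphenyl B ring and C6 carries an (E)-geranyl chain.
2. C2 is the only stereocentre. It is benzylic to an electron-rich arene, bound to O1 and β to the C4 carbonyl, so base (E1cB retro-oxa-Michael opening to the chalcone) or strong hot acid (ionisation of C2–O1) erases it.
3. C6 lies between the 5-OH (hydrogen-bonded to C4=O) and the 7-OH. The trisubstituted alkenes C2''=C3'' and C6''=C7'' are easily protonated, after which a flanking phenol closes a chroman, and the E geometry at C2''=C3'' has to be brought in intact.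
4. The 6-geranyl and 8-geranyl skeletons differ only in which of the two oxygens ortho to the acyl-bearing carbon C4a becomes O1.
5. The real difficulty is therefore a pair of selections: the absolute configuration at a labile C2, and the position of the ring oxygen relative to the chain. Both must be made beside an acid-sensitive diene and without strongly basic late steps.
6. The first feature exploited is that C8a (bearing O1) is para to C6. An A ring that still lacks C4 has a mirror plane through C6 and C8a, so C4a and C8 are equivalent.
7. The second feature is the one the key step uses. The segment C4(=O)–C3H2–C2H(Ar)–O1 of ring C is constitutionally a formyl C4–H bond added across a C2=C3 aryl enol ether, with C3 unsubstituted and H as the fourth ligand on C2.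

## Logic of the disconnections

**13 ⇒ 12.** No skeletal bond is cut; O5–H and O7–H are exchanged for O–CH2OCH3 acetals. These acetals direct both metalations further back, keep O5 from chelating the metal of the key step, and prevent the phenoxide formation that would start opening of ring C. There is no gain in skeleton, but every earlier step may be basic or organometallic. The demand is that the last step frees two phenols beside the diene without touching C2, hence a short, cold acetal exchange.

**12 ⇒ 11 (key).** The bonds cut are C3–C4 and C2–H. In one sentence, the route is an enantioselective intramolecular alkene hydroacylation of 11.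
- Reason for the cut: the O1–C2 bond, whose reversible formation is the weakness of the customary closure, is already present as an enol ether. It is neither made nor broken when the stereocentre is set.
- Gain: ring C and the stereocentre both vanish, and 11 is an achiral isomer of 12.
- Demand: endo regiochemistry, hydride delivery to the Re face of C2, indifference to the geranyl alkenes, and a neutral medium.

**11 ⇒ 8.** The bond cut is C4–C4a. In 8 the two remaining ring C–H positions are related by the mirror plane through C6 and C8a, so formylation at either gives the same compound with the chain necessarily at C6. The 6/8 problem is removed by symmetry and not by selectivity. The formylation must be nucleophilic (metalation), because electrophilic formylating agents would attack the enol-ether carbon C3.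

**8 ⇒ 5 + 6.** The bond cut is C6–C1''. C6 is the only ring position flanked by two acetal oxygens, and the E alkene is bought in 6. Ten carbons are joined in one convergent step. The demand is site-selective metalation among three ring C–H positions and attack at C1'' (SN2, not SN2').

**5 ⇒ 4.** The bond cut is C2=C3. An aryl 1-arylvinyl ether is a methylenated aryl ester, and C3 is a single carbon without substituents. O1–C2 becomes a plain ester bond. The demand is an olefination of an ester carbonyl that is neither acidic nor strongly basic.

**4 ⇒ 3.** The bonds cut are the two O–CH2 acetal bonds at O5 and O7. The two hydroxyls of 3 are equivalent, so no selectivity is required.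

**3 ⇒ 1 + 2.** The bond cut is O1–C2 (acyl). The three hydroxyls of 1 are equivalent, and whichever is acylated becomes O1. 2 brings in C2 and the whole B ring. Only the degree of acylation has to be controlled.

## Other disconnections considered

**Alternative 1:** (the first that comes to mind) Cut O1–C2.
- Forward key step: Claisen–Schmidt condensation to the 2',4',6'-trihydroxy-3'-geranyl-3,4-dimethoxychalcone A1, then 6-endo-trig oxa-Michael closure.
- Regiochemistry: A1 has two non-equivalent hydroxyls ortho to the carbonyl. Closure through the one next to the chain leads to the 8-geranyl isomer A2, so extra differentiation of the phenols would be needed.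
- Stereochemistry: the stereo-defining bond is the same bond whose reversible cleavage racemises the product. Any catalyst control therefore works against equilibration, and an unactivated 2'-hydroxychalcone offers a catalyst little to hold.
- Preference: the chosen plan sets C2 by C–H and C–C bond formation, which does not revert.

**Alternative 2:** Cut C2–C1'.
- Forward key step: catalytic asymmetric conjugate addition of 3,4-dimethoxyphenylboronic acid A4 to 6-geranyl-5,7-bis(methoxymethoxy)chromone A3.
- Merit: the reaction type is established.
- Step economy: A3 must first be made regiodefined, with the two-carbon C2–C3 unit built on a differentiated A ring. This costs several more steps than the chosen plan.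
- Mechanism: the 5,7-dioxygenation and the peri 5-alkoxy group lower the electrophilicity of C2, so protodeboronation of the electron-rich A4 can be expected to compete in the protic media these additions need.
- Use: the plan is kept as the fallback for the key step.

**Alternative 3:** Cut C4–C4a after O1–C2 has been set.
- Forward sequence: Mitsunobu inversion of ethyl (R)-3-(3,4-dimethoxyphenyl)-3-hydroxypropanoate A5 by the symmetric A-ring phenol, saponification to the (S)-3-aryl-3-aryloxypropanoic acid A6, and intramolecular Friedel–Crafts acylation at either equivalent ortho carbon.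
- Merit: it shares the symmetry argument of the chosen plan.
- Stereochemistry: the configuration rests on an SN2 displacement at a veratryl-type carbinol that ionises readily.
- Compatibility: the acylating media (strong Brønsted or Lewis acids) are incompatible with the acetals, the diene and the benzylic ether. An anionic variant would expose a β-aryloxy carbonyl compound to E1cB loss of the phenoxide.
- Step economy: it needs a separate asymmetric step and is longer.

Key step: step 6

Assumption: the sense of induction of the ligand on this substrate class cannot be derived from first principles. The DTBM-SEGPHOS enantiomer that leads to hydride delivery to the Re face of C2 is chosen by trial.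

## Steps

Step 1
Reactants: 1 phloroglucinol (benzene-1,3,5-triol); 2 3,4-dimethoxybenzoyl chloride
Product: 3 3,5-dihydroxyphenyl 3,4-dimethoxybenzoate
Conditions: 1 (4 equiv), Et3N, THF, 0 °C to rt; aqueous wash removes excess 1
Reagents that add atoms: none
Why: O-Acylation of a phenol with an acid chloride; the three hydroxyls of 1 are equivalent, so only over-acylation must be held back, which the excess of water-soluble 1 should do. The acylated oxygen becomes O1 and the acyl carbon becomes C2.

Step 2
Reactants: 3 3,5-dihydroxyphenyl 3,4-dimethoxybenzoate
Product: 4 3,5-bis(methoxymethoxy)phenyl 3,4-dimethoxybenzoate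
Conditions: MOMCl, i-Pr2NEt, CH2Cl2, 0 °C to rt
Reagents that add atoms: chloromethyl methyl ether, COCCl
Why: Standard phenol alkylation to methoxymethyl acetals; the two hydroxyls are equivalent and the hindered amine should leave the aryl ester untouched.

Step 3
Reactants: 4 3,5-bis(methoxymethoxy)phenyl 3,4-dimethoxybenzoate
Product: 5 4-{1-[3,5-bis(methoxymethoxy)phenoxy]ethenyl}-1,2-dimethoxybenzene
Conditions: Cp2TiMe2, toluene, 70 °C, dark; filtration through basic alumina
Reagents that add atoms: dimethyltitanocene (Petasis reagent), [CH3-].[CH3-].[cH-]1cccc1.[cH-]1cccc1.[Ti+4]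
Why: Petasis methylenation of an ester carbonyl, a reaction type known for aryl benzoates. The medium is neither acidic nor basic, so acetals and methyl ethers survive, and the acid-labile enol ether is kept away from silica.

Step 4
Reactants: 5 4-{1-[3,5-bis(methoxymethoxy)phenoxy]ethenyl}-1,2-dimethoxybenzene; 6 geranyl bromide, (2E)-1-bromo-3,7-dimethylocta-2,6-diene
Product: 8 4-(1-{4-[(2E)-3,7-dimethylocta-2,6-dien-1-yl]-3,5-bis(methoxymethoxy)phenoxy}ethenyl)-1,2-dimethoxybenzene, via C6-aryllithium 7 (not isolated)
Conditions: n-BuLi, THF, −20 to 0 °C; then 6, −78 °C to rt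
Reagents that add atoms: none
Why: Directed ortho-metalation followed by SN2 allylation. The C–H between the two chelating acetal oxygens is the most acidified and best pre-complexed site, while the two sites next to the bulky, weakly Lewis-basic enol-ether oxygen are screened. The primary allylic bromide should react at C1'' with the E alkene unchanged.

Step 5
Reactants: 8 4-(1-{4-[(2E)-3,7-dimethylocta-2,6-dien-1-yl]-3,5-bis(methoxymethoxy)phenoxy}ethenyl)-1,2-dimethoxybenzene
Product: 11 2-{[1-(3,4-dimethoxyphenyl)ethenyl]oxy}-5-[(2E)-3,7-dimethylocta-2,6-dien-1-yl]-4,6-bis(methoxymethoxy)benzaldehyde, via C4a-aryllithium 9 (not isolated), via lithium hemiaminal alkoxide 10 (not isolated)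
Conditions: n-BuLi, THF, −40 to 0 °C; DMF, −78 to 0 °C; H2O
Reagents that add atoms: N,N-dimethylformamide, CN(C)C=O
Why: Second directed ortho-metalation and formylation with DMF. Only two ring C–H positions remain, and they are symmetry-equivalent, each lying between an acetal oxygen and the enol-ether oxygen, so a single aldehyde must result with the chain meta to it (C6). The tetrahedral adduct collapses only on aqueous work-up.

Step 6
Reactants: 11 2-{[1-(3,4-dimethoxyphenyl)ethenyl]oxy}-5-[(2E)-3,7-dimethylocta-2,6-dien-1-yl]-4,6-bis(methoxymethoxy)benzaldehyde
Product: 12 (2S)-2-(3,4-dimethoxyphenyl)-6-[(2E)-3,7-dimethylocta-2,6-dien-1-yl]-5,7-bis(methoxymethoxy)-2,3-dihydro-4H-chromen-4-one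
Conditions: [Rh(cod)Cl]2 (2.5 mol %), DTBM-SEGPHOS (5 mol %; the antipode that gives 2S), NaBArF4 (5 mol %), 4 Å MS, 1,4-dioxane, 80 °C
Reagents that add atoms: none
Why: Proposed new method: a cationic Rh(I)–bisphosphine binds the enol-ether alkene of 11, inserts into the formyl C4–H bond, transfers the hydride to C2 by syn migratory insertion so that rhodium ends on the unsubstituted terminus C3, and closes the resulting seven-membered acyl–alkyl rhodacycle by C3–C4 reductive elimination, an isomerisation that needs no other reagent. The closest known reaction type is the enantioselective endo-selective hydroacylation of 2-(2-arylallyl)benzaldehydes to 3-aryl-1-tetralones, the all-carbon analogue in which O1 is a CH2 group, together with the hydroacylation of ether-tethered alkenes in 2-(allyloxy)benzaldehydes; an α-aryloxystyrene as acceptor has not been shown. The pyranone ring closes in a formal 6-endo-trig mode, since the 5-exo mode would need a tertiary rhodium alkyl at C2 carrying both aryl and aryloxy groups and is disfavoured on steric grounds. C2 is the only new stereocentre and is controlled by the ligand alone: the chiral pocket has to present the Re face of C2 to the Rh–H bond, which gives 2S, and because insertion can be reversible the selection is completed in the irreversible reductive elimination inside the same pocket. Regiochemistry (6- against 8-geranyl) needs no selection here, because only O1, the oxygen para to C6, carries an alkene. Chemoselectivity rests on the substrate: the trisubstituted geranyl alkenes bind cationic rhodium poorly and cannot reach the acyl centre through a small ring, the acceptor alkene has no allylic hydrogen and cannot isomerise away, and O5 stays protected because a free 5-OH would chelate rhodium on the side of C4 that faces away from O1. Chelation by the alkene keeps the acyl hydride coordinatively saturated, which is the usual defence against decarbonylation. The product forms in a neutral aprotic medium in which retro-oxa-Michael opening of 12 has no base or acid to start it.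

Step 7
Reactants: 12 (2S)-2-(3,4-dimethoxyphenyl)-6-[(2E)-3,7-dimethylocta-2,6-dien-1-yl]-5,7-bis(methoxymethoxy)-2,3-dihydro-4H-chromen-4-one
Product: 13 (2S)-2-(3,4-dimethoxyphenyl)-6-[(2E)-3,7-dimethylocta-2,6-dien-1-yl]-5,7-dihydroxy-2,3-dihydro-4H-chromen-4-one (target)
Conditions: HCl (1.25 M in MeOH), MeOH/THF, 0 °C to rt, short contact, NaHCO3 quench
Reagents that add atoms: none
Why: Acid-catalysed acetal exchange, the usual release of phenols in prenylated and geranylated flavonoids. Phenolic methoxymethyl acetals should cleave faster than the trisubstituted alkenes are protonated at this acidity and temperature. C2 is not involved, and ring opening needs base or hot strong acid.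

## Compound list

1 | phloroglucinol | Oc1cc(O)cc(O)c1 | starting material
2 | 3,4-dimethoxybenzoyl chloride | COc1ccc(C(=O)Cl)cc1OC | starting material
3 | 3,5-dihydroxyphenyl 3,4-dimethoxybenzoate | COc1ccc(C(=O)Oc2cc(O)cc(O)c2)cc1OC | intermediate
4 | 3,5-bis(methoxymethoxy)phenyl 3,4-dimethoxybenzoate | COCOc1cc(OCOC)cc(OC(=O)c2ccc(OC)c(OC)c2)c1 | intermediate
5 | 4-{1-[3,5-bis(methoxymethoxy)phenoxy]ethenyl}-1,2-dimethoxybenzene | COCOc1cc(OCOC)cc(OC(=C)c2ccc(OC)c(OC)c2)c1 | intermediate
6 | geranyl bromide | CC(C)=CCC/C(C)=C/CBr | starting material
7 | {4-[1-(3,4-dimethoxyphenyl)ethenyloxy]-2,6-bis(methoxymethoxy)phenyl}lithium | [Li]c1c(OCOC)cc(OC(=C)c2ccc(OC)c(OC)c2)cc1OCOC | intermediate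
8 | 4-(1-{4-[(2E)-3,7-dimethylocta-2,6-dien-1-yl]-3,5-bis(methoxymethoxy)phenoxy}ethenyl)-1,2-dimethoxybenzene | COCOc1cc(OC(=C)c2ccc(OC)c(OC)c2)cc(OCOC)c1C/C=C(\C)CCC=C(C)C | intermediate
9 | aryllithium of 8, lithiated between the enol-ether oxygen and one acetal oxygen | COCOc1c([Li])c(OC(=C)c2ccc(OC)c(OC)c2)cc(OCOC)c1C/C=C(\C)CCC=C(C)C | intermediate
10 | lithium α-(dimethylamino)benzyl alkoxide from 9 and DMF (racemic at the carbinol carbon) | COCOc1c(C([O-])N(C)C)c(OC(=C)c2ccc(OC)c(OC)c2)cc(OCOC)c1C/C=C(\C)CCC=C(C)C.[Li+] | intermediate
11 | 2-{[1-(3,4-dimethoxyphenyl)ethenyl]oxy}-5-geranyl-4,6-bis(methoxymethoxy)benzaldehyde | COCOc1c(C=O)c(OC(=C)c2ccc(OC)c(OC)c2)cc(OCOC)c1C/C=C(\C)CCC=C(C)C | intermediate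
12 | (2S)-2-(3,4-dimethoxyphenyl)-6-geranyl-5,7-bis(methoxymethoxy)chroman-4-one | COc1ccc([C@@H]2CC(=O)c3c(cc(OCOC)c(C/C=C(\C)CCC=C(C)C)c3OCOC)O2)cc1OC | intermediate
13 | (2S)-2-(3,4-dimethoxyphenyl)-6-geranyl-5,7-dihydroxychroman-4-one | COc1ccc([C@@H]2CC(=O)c3c(cc(O)c(C/C=C(\C)CCC=C(C)C)c3O)O2)cc1OC | target

## Step count and least certain steps

Total: 7 steps. Longest linear sequence: 7 steps (1 → 13).

**Step 6 (key step, proposed new method).**
- Decarbonylation is the first likely failure. The electron-rich, 1,1-disubstituted alkene may bind rhodium too weakly, so the hindered 2,6-dioxygenated aroyl rhodium hydride loses CO before insertion.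
- Polar closure is the second. Lewis-acidic rhodium or adventitious acid may trigger attack of the nucleophilic carbon C3 on the formyl group (the natural-polarity aldol-type path), or hydrolysis of the enol ether.
- Facial discrimination may also be modest, because both groups on C2 are flat aromatic residues.
- Fallback (known chemistry), from 11 back to 12:
  - The enol ether of 11 is hydrolysed with oxalic acid in wet THF to the regiodefined 3-geranyl-6-hydroxy-2,4-bis(methoxymethoxy)benzaldehyde F1.
  - Ethynylmagnesium bromide gives the propargylic alcohol F2, and MnO2 gives the ynone F3.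
  - Amine-promoted 6-endo-dig oxa-Michael closure gives 6-geranyl-5,7-bis(methoxymethoxy)chromone F4.
  - Asymmetric conjugate addition of commercial 3,4-dimethoxyphenylboronic acid, catalysed by Rh(I)/chiral bisphosphine or Pd(II)/pyridine-oxazoline, gives 12.
  - The symmetry-based placement of the chain is retained, and only the way C2 is set changes.

**Step 4.**
- Metalation may occur in part at a site next to the enol-ether oxygen and misplace the chain.
- Butyllithium may add across the styrene-type alkene (carbolithiation) before deprotonation is complete.
- Fallback, from 4 back to 8: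
  - The aroyl group of 4 is removed by methanolysis (K2CO3, MeOH) to give 3,5-bis(methoxymethoxy)phenol F5.
  - Silylation (TIPSCl, imidazole) gives the triisopropylsilyl ether F6, whose bulky, non-coordinating silyloxy group shields both neighbouring positions.
  - Metalation and alkylation with 6 give the 4-geranyl silyl ether F7.
  - Fluoride gives 4-geranyl-3,5-bis(methoxymethoxy)phenol F8, acylation with 2 gives the ester F9, and Petasis methylenation gives 8.
  - The chain is thus installed before any enol ether exists.

**Step 5.**
- Competing processes are carbolithiation of the enol ether, deprotonation of the benzylic-allylic C1'' methylene that both acetals flank, and attack of the new aryllithium on its own alkene.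
- Fallback, from 8 back to 11, with no organolithium in the presence of the enol ether:
  - 8 is hydrolysed (oxalic acid, wet THF) to 4-geranyl-3,5-bis(methoxymethoxy)phenol F8.
  - Casnati–Skattebøl ortho-formylation (MgCl2, Et3N, paraformaldehyde), again at either of two equivalent positions, gives the salicylaldehyde F1.
  - NaBH4 reduction of commercial 2-bromo-3',4'-dimethoxyacetophenone gives 2-bromo-1-(3,4-dimethoxyphenyl)ethanol F10.
  - Mitsunobu etherification of F1 with F10 gives the β-bromo ether F11, and E2 elimination (t-BuOK, THF, 0 °C) gives 11.

**Step 7.**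
- Protonation of C2''=C3'' followed by capture by the freed 5-OH or 7-OH (chroman formation) may compete with acetal cleavage.
- Prolonged acid contact may erode the configuration at C2 by ionisation of the benzylic C2–O1 bond.
- Fallback, from 12 to 13 without any Brønsted acid:
  - The aromatic acetals are exchanged for silyl ethers with TESOTf/2,2'-bipyridyl in CH2Cl2 to give the 5,7-bis(triethylsilyl) ether F12.
  - F12 is cleaved with pyridine-buffered HF·pyridine in THF to give 13.

## Further compounds

F1 | step 6 | 3-geranyl-6-hydroxy-2,4-bis(methoxymethoxy)benzaldehyde | COCOc1c(C=O)c(O)cc(OCOC)c1C/C=C(\C)CCC=C(C)C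
F2 | step 6 | 1-[3-geranyl-6-hydroxy-2,4-bis(methoxymethoxy)phenyl]prop-2-yn-1-ol (racemic) | COCOc1c(C(O)C#C)c(O)cc(OCOC)c1C/C=C(\C)CCC=C(C)C
F3 | step 6 | 1-[3-geranyl-6-hydroxy-2,4-bis(methoxymethoxy)phenyl]prop-2-yn-1-one | COCOc1c(C(=O)C#C)c(O)cc(OCOC)c1C/C=C(\C)CCC=C(C)C
F4 | step 6 | 6-geranyl-5,7-bis(methoxymethoxy)-4H-chromen-4-one (same structure as A3) | COCOc1cc2occc(=O)c2c(OCOC)c1C/C=C(\C)CCC=C(C)C
F5 | step 4 | 3,5-bis(methoxymethoxy)phenol | COCOc1cc(O)cc(OCOC)c1
F6 | step 4 | [3,5-bis(methoxymethoxy)phenoxy]triisopropylsilane | COCOc1cc(O[Si](C(C)C)(C(C)C)C(C)C)cc(OCOC)c1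
F7 | step 4 | [4-geranyl-3,5-bis(methoxymethoxy)phenoxy]triisopropylsilane | COCOc1cc(O[Si](C(C)C)(C(C)C)C(C)C)cc(OCOC)c1C/C=C(\C)CCC=C(C)C
F8 | step 4 | 4-geranyl-3,5-bis(methoxymethoxy)phenol | COCOc1cc(O)cc(OCOC)c1C/C=C(\C)CCC=C(C)C
F9 | step 4 | 4-geranyl-3,5-bis(methoxymethoxy)phenyl 3,4-dimethoxybenzoate | COCOc1cc(OC(=O)c2ccc(OC)c(OC)c2)cc(OCOC)c1C/C=C(\C)CCC=C(C)C
F10 | step 5 | 2-bromo-1-(3,4-dimethoxyphenyl)ethanol (racemic) | COc1ccc(C(O)CBr)cc1OC
F11 | step 5 | 2-[2-bromo-1-(3,4-dimethoxyphenyl)ethoxy]-5-geranyl-4,6-bis(methoxymethoxy)benzaldehyde (racemic) | COCOc1c(C=O)c(OC(CBr)c2ccc(OC)c(OC)c2)cc(OCOC)c1C/C=C(\C)CCC=C(C)C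
F12 | step 7 | (2S)-2-(3,4-dimethoxyphenyl)-6-geranyl-5,7-bis(triethylsilyloxy)chroman-4-one | COc1ccc([C@@H]2CC(=O)c3c(cc(O[Si](CC)(CC)CC)c(C/C=C(\C)CCC=C(C)C)c3O[Si](CC)(CC)CC)O2)cc1OC
A1 | alternative 1 | (E)-1-[3-geranyl-2,4,6-trihydroxyphenyl]-3-(3,4-dimethoxyphenyl)prop-2-en-1-one | COc1ccc(/C=C/C(=O)c2c(O)cc(O)c(C/C=C(\C)CCC=C(C)C)c2O)cc1OC
A2 | alternative 1 | 2-(3,4-dimethoxyphenyl)-8-geranyl-5,7-dihydroxychroman-4-one | COc1ccc(C2CC(=O)c3c(O)cc(O)c(C/C=C(\C)CCC=C(C)C)c3O2)cc1OC
A3 | alternative 2 | 6-geranyl-5,7-bis(methoxymethoxy)-4H-chromen-4-one | COCOc1cc2occc(=O)c2c(OCOC)c1C/C=C(\C)CCC=C(C)C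
A4 | alternative 2 | 3,4-dimethoxyphenylboronic acid | COc1ccc(B(O)O)cc1OC
A5 | alternative 3 | ethyl (R)-3-(3,4-dimethoxyphenyl)-3-hydroxypropanoate | COc1ccc([C@@H](CC(=O)OCC)O)cc1OC
A6 | alternative 3 | (S)-3-(3,4-dimethoxyphenyl)-3-[4-geranyl-3,5-bis(methoxymethoxy)phenoxy]propanoic acid | COc1ccc([C@H](CC(=O)O)Oc2cc(OCOC)c(C/C=C(\C)CCC=C(C)C)c(OCOC)c2)cc1OC
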